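## Retrosynthetic overview

1. Numbering used in the text (labdane type): ring A = C1–C5 plus C10 (Br on C3; CH3 and 4-methylpent-3-enyl on C4), ring B = C5–C10, C12 = exocyclic CH2 on C8, C11 = benzylic CH2 on C9.
2. Enabling feature: C9 of ring B carries the benzylic C11 and sits next to the exocyclic C8=C12 alkene. With the ring B bond C9–C10 opened, C9 is the CH end of a C8=C9 alkene whose C8 bears an allylic silicon on C12, so C9–C11 is a vinyl–benzyl bond that a terminal alkyne C8≡C9 can make.
3. Key disconnection (C9–C11): one-pot syn-carbocupration of the C8≡C9 alkyne with Me3SiCH2Cu (makes C8–C12) and benzylation of the alkenylcopper with an ortho-acyloxybenzyl bromide (makes C9–C11). This completes the C27 skeleton and stores the C9 configuration (alkene geometry) and the exocyclic methylene (allylsilane).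
4. Rings: ring A, then ring B, in one biomimetic cascade from a bromonium ion released inside the chain from an enantiopure C3-bromo/C4-silyloxy pair (no external Br+) and ended by the allylsilane. C3 and C4 come from Sharpless epoxidation of geraniol and SN2 opening by bromide.
5. Chain assembly: geraniol (C2–C4 and the side chain) + methyl acetoacetate (C1, C10, C5, C6) + 1-(trimethylsilyl)propyne (C7–C9); the arene ring is bought as methyl 4-hydroxy-3-methylbenzoate.

Key step: step 14

## Route

Step 1
Reactants: 1 methyl 4-hydroxy-3-methylbenzoate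
Product: 2 methyl 3-bromo-4-hydroxy-5-methylbenzoate
Conditions: NBS, MeCN, 0 °C → rt
Reagents that add atoms: N-bromosuccinimide, O=C1CCC(=O)N1Br
Why: Electrophilic aromatic bromination; the phenol directs ortho/para, and with the para and one ortho position occupied only the remaining ortho carbon is open.

Step 2
Reactants: 2 methyl 3-bromo-4-hydroxy-5-methylbenzoate
Product: 3 methyl 3-bromo-5-methyl-4-(pivaloyloxy)benzoate
Conditions: t-BuCOCl, Et3N, DMAP (cat.), CH2Cl2, 0 °C → rt
Reagents that add atoms: pivaloyl chloride, CC(C)(C)C(=O)Cl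
Why: DMAP-catalysed O-acylation; the pivalate keeps the phenol from quenching the organocopper reagent of step 14 and from trapping the C8 cation in step 15, and is removed in the final saponification.

Step 3
Reactants: 3 methyl 3-bromo-5-methyl-4-(pivaloyloxy)benzoate
Product: 4 methyl 3-bromo-5-(bromomethyl)-4-(pivaloyloxy)benzoate
Conditions: NBS, AIBN (cat.), PhCF3, 80 °C
Reagents that add atoms: N-bromosuccinimide, O=C1CCC(=O)N1Br
Why: Wohl–Ziegler radical bromination; the ring methyl is the only benzylic C–H position.

Step 4
Reactants: 5 geraniol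
Product: 6 (2S,3S)-2,3-epoxygeraniol
Conditions: Ti(OiPr)4 (cat.), L-(+)-diethyl tartrate (cat.), t-BuOOH, 4 Å molecular sieves, CH2Cl2, −20 °C
Reagents that add atoms: tert-butyl hydroperoxide, CC(C)(C)OO
Why: Sharpless asymmetric epoxidation; the titanium tartrate binds the allylic alcohol, so only the 2,3-alkene reacts (the distal trisubstituted alkene is untouched), and L-(+)-tartrate delivers oxygen to the face that gives the (2S,3S)-epoxide, which fixes the future C3 and C4.

Step 5
Reactants: 6 (2S,3S)-2,3-epoxygeraniol
Product: 7 (2S,3S)-2,3-epoxygeranyl p-toluenesulfonate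
Conditions: TsCl, Et3N, DMAP (cat.), CH2Cl2, 0 °C
Reagents that add atoms: p-toluenesulfonyl chloride, Cc1ccc(cc1)S(Cl)(=O)=O
Why: Sulfonylation of the primary alcohol gives an SN2-active leaving group without touching the epoxide.

Step 6
Reactants: 7 (2S,3S)-2,3-epoxygeranyl p-toluenesulfonate; 8 methyl acetoacetate
Product: 9 methyl 5-[(2S,3S)-3-methyl-3-(4-methylpent-3-enyl)oxiran-2-yl]-3-oxopentanoate
Conditions: 8, NaH then n-BuLi, THF, 0 °C; 7, 0 °C → rt; aq. work-up
Reagents that add atoms: none
Why: γ-Alkylation of the acetoacetate dianion by SN2 at the primary tosylate (the epoxide carbons are a hindered CH and a fully substituted carbon and should not be attacked), adding C1, C10, C5 and C6.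

Step 7
Reactants: 9 epoxy β-keto ester
Product: 10 methyl (2Z)-3-(diethoxyphosphoryloxy)-5-[(2S,3S)-3-methyl-3-(4-methylpent-3-enyl)oxiran-2-yl]pent-2-enoate
Conditions: NaH, Et2O, 0 °C; (EtO)2P(O)Cl
Reagents that add atoms: diethyl chlorophosphate, CCOP(=O)(Cl)OCC
Why: O-Phosphorylation of the chelated sodium enolate, which should give the (Z)-enol phosphate.

Step 8
Reactants: 10 (Z)-enol phosphate
Product: 11 methyl (2E)-3-methyl-5-[(2S,3S)-3-methyl-3-(4-methylpent-3-enyl)oxiran-2-yl]pent-2-enoate
Conditions: Me2CuLi, Et2O, −78 → −45 °C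
Reagents that add atoms: lithium dimethylcuprate (Me2CuLi), [Li+].C[Cu-]C
Why: Cuprate addition–elimination on the β-phosphoryloxy enoate with retention of geometry, which sets the (E)-trisubstituted C5=C10 alkene and its methyl group; the hindered epoxide is inert at this temperature.

Step 9
Reactants: 11 (E)-epoxy enoate
Product: 12 (2E)-3-methyl-5-[(2S,3S)-3-methyl-3-(4-methylpent-3-enyl)oxiran-2-yl]pent-2-en-1-ol
Conditions: i-Bu2AlH, CH2Cl2, −78 °C; aq. work-up
Reagents that add atoms: none
Why: 1,2-Reduction of the conjugated ester to the allylic alcohol at low temperature, where the trisubstituted epoxide should survive.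

Step 10
Reactants: 12 epoxy allylic alcohol
Product: 14 (2S,3S)-3-[(3E)-5-bromo-3-methylpent-3-enyl]-2-methyl-2-(4-methylpent-3-enyl)oxirane, via allylic mesylate 13 (not isolated)
Conditions: MsCl, Et3N, THF, −40 °C; then LiBr, 0 °C
Reagents that add atoms: lithium bromide, [Li+].[Br-]
Why: Mesylation and SN2 displacement by bromide under neutral conditions, which keep the alkene geometry and the epoxide.

Step 11
Reactants: 14 epoxy allylic bromide; 15 1-(trimethylsilyl)propyne
Product: 17 (2S,3S)-2-methyl-3-[(3E)-3-methyloct-3-en-7-ynyl]-2-(4-methylpent-3-enyl)oxirane, via silylated enyne 16 (not isolated)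
Conditions: 15, n-BuLi, THF, −78 °C; 14, −78 → −20 °C; then K2CO3 (cat.), MeOH, rt
Reagents that add atoms: none
Why: Propargylation of the allylic bromide by lithiated silylpropyne (SN2 at the propargylic carbon, the silyl group suppressing the allenyl mode), followed by methanolysis of the alkynyl C–Si bond to unveil the terminal alkyne C8≡C9.

Step 12
Reactants: 17 epoxy dienyne
Product: 18 (6S,7R,10E)-7-bromo-2,6,10-trimethylpentadeca-2,10-dien-14-yn-6-ol
Conditions: Li2NiBr4, THF, 0 °C → rt; aq. work-up
Reagents that add atoms: dilithium tetrabromonickelate (Li2NiBr4), [Li+].[Li+].[Ni+2].[Br-].[Br-].[Br-].[Br-]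
Why: SN2 opening of the epoxide by a soft, non-acidic bromide source at the less substituted carbon C3 with inversion, which should give the anti bromohydrin with the C3 bromide already in its final configuration.

Step 13
Reactants: 18 bromohydrin
Product: 19 triethylsilyl ether of 18 (tertiary C4–OSiEt3, secondary C3–Br)
Conditions: Et3SiOTf, 2,6-lutidine, CH2Cl2, −78 °C
Reagents that add atoms: triethylsilyl trifluoromethanesulfonate, CC[Si](CC)(CC)OS(=O)(=O)C(F)(F)F
Why: Silylation of the tertiary alcohol with a silyl triflate and a hindered pyridine, a base too weak to close the bromohydrin back to the epoxide; the silyl ether protects the alcohol in step 14 and is the leaving group of step 15.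

Step 14
Reactants: 19 silylated bromohydrin alkyne; 4 methyl 3-bromo-5-(bromomethyl)-4-(pivaloyloxy)benzoate
Product: 21 fully assembled (2Z,6E)-allylsilane polyene (cyclisation substrate), via alkenylcopper 20 (not isolated)
Conditions: Me3SiCH2MgCl, CuBr·SMe2, Et2O/Me2S, −45 °C; 19, −25 °C; then 4, DMPU, −30 → 0 °C
Reagents that add atoms: (trimethylsilyl)methylmagnesium chloride, C[Si](C)(C)C[Mg]Cl
Why: Me3SiCH2Cu·MgBrCl should add across the terminal alkyne by a four-centre syn-carbocupration that puts copper on the terminal carbon C9 and the silylmethyl carbon C12 on C8, and the alkenylcopper 20 then displaces the benzylic bromide of 4 with retention of alkene geometry, forming C9–C11. The closest known reaction type is the Normant carbocupration of 1-alkynes with alkylcopper–magnesium halide reagents followed by alkylation of the alkenylcopper, the classical entry to stereodefined trisubstituted alkenes. The step closes no ring and creates no stereocentre itself, but it makes two C–C bonds in one operation and completes the C27 skeleton from three simple pieces. The geometry it fixes (C7 trans to C11, C12 cis to C11) is what the chair transition state of step 15 converts into the equatorial C9 substituent, and the silicon on C12 is what later forces the C8 cation to collapse to the exocyclic C8=C12 alkene. The step needs regio- and syn-selectivity, secured by the terminal alkyne and the concerted addition, and chemoselectivity, secured because organocopper reagents of monovalent copper leave esters, the aryl bromide and the hindered secondary bromide alone, the tertiary alcohol is silylated, and only the benzylic C–Br of 4 is SN2-active.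

Step 15
Reactants: 21 allylsilane polyene
Product: 22 callophycoic acid H methyl ester O-pivalate (3R,4R,5S,9R,10S)
Conditions: Me3SiOTf, 2,6-di-tert-butyl-4-methylpyridine, CH2Cl2, −78 → −20 °C
Reagents that add atoms: none
Why: Bromonium-ion-initiated polyene bicyclisation with Hosomi–Sakurai-type termination: the silyl triflate abstracts the tertiary silyloxy group with anchimeric help from the C3 bromine, the bromonium ion is opened at C4 by the C5=C10 alkene anti to bromine (fixing C4 relative to the pre-set C3), the chair–chair relay through the two E-configured alkenes sets the trans ring fusion (C5, C10) and the equatorial C9 substituent, and loss of silicon from C12 gives only the exocyclic alkene while regenerating the silyl triflate.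

Step 16
Reactants: 22 protected bicycle
Product: 23 callophycoic acid H
Conditions: LiOH, THF/MeOH/H2O, 45 °C; then aq. HCl
Reagents that add atoms: lithium hydroxide, [Li+].[OH-]
Why: Saponification of the methyl ester and the aryl pivalate; the equatorial, neopentyl-type C3 bromide has no antiperiplanar hydrogen and should resist elimination and substitution.

## Compound list

1 | methyl 4-hydroxy-3-methylbenzoate | COC(=O)c1ccc(O)c(C)c1 | starting material
2 | methyl 3-bromo-4-hydroxy-5-methylbenzoate | COC(=O)c1cc(C)c(O)c(Br)c1 | intermediate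
3 | methyl 3-bromo-5-methyl-4-(pivaloyloxy)benzoate | COC(=O)c1cc(C)c(OC(=O)C(C)(C)C)c(Br)c1 | intermediate
4 | methyl 3-bromo-5-(bromomethyl)-4-(pivaloyloxy)benzoate | COC(=O)c1cc(CBr)c(OC(=O)C(C)(C)C)c(Br)c1 | intermediate
5 | geraniol | CC(C)=CCC/C(C)=C/CO | starting material
6 | (2S,3S)-2,3-epoxygeraniol | CC(C)=CCC[C@]1(C)O[C@H]1CO | intermediate
7 | (2S,3S)-2,3-epoxygeranyl p-toluenesulfonate | CC(C)=CCC[C@]1(C)O[C@H]1COS(=O)(=O)c1ccc(C)cc1 | intermediate
8 | methyl acetoacetate | CC(=O)CC(=O)OC | starting material
9 | methyl 5-[(2S,3S)-3-methyl-3-(4-methylpent-3-enyl)oxiran-2-yl]-3-oxopentanoate | CC(C)=CCC[C@]1(C)O[C@H]1CCC(=O)CC(=O)OC | intermediate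
10 | methyl (2Z)-3-(diethoxyphosphoryloxy)-5-[(2S,3S)-3-methyl-3-(4-methylpent-3-enyl)oxiran-2-yl]pent-2-enoate | CC(C)=CCC[C@]1(C)O[C@H]1CC/C(OP(=O)(OCC)OCC)=C/C(=O)OC | intermediate
11 | methyl (2E)-3-methyl-5-[(2S,3S)-3-methyl-3-(4-methylpent-3-enyl)oxiran-2-yl]pent-2-enoate | CC(C)=CCC[C@]1(C)O[C@H]1CC/C(C)=C/C(=O)OC | intermediate
12 | (2E)-3-methyl-5-[(2S,3S)-3-methyl-3-(4-methylpent-3-enyl)oxiran-2-yl]pent-2-en-1-ol | CC(C)=CCC[C@]1(C)O[C@H]1CC/C(C)=C/CO | intermediate
13 | methanesulfonate of 12 | CC(C)=CCC[C@]1(C)O[C@H]1CC/C(C)=C/COS(C)(=O)=O | intermediate (not isolated)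
14 | (2S,3S)-3-[(3E)-5-bromo-3-methylpent-3-enyl]-2-methyl-2-(4-methylpent-3-enyl)oxirane | CC(C)=CCC[C@]1(C)O[C@H]1CC/C(C)=C/CBr | intermediate
15 | 1-(trimethylsilyl)propyne | CC#C[Si](C)(C)C | starting material
16 | C-trimethylsilyl derivative of alkyne 17 | CC(C)=CCC[C@]1(C)O[C@H]1CC/C(C)=C/CCC#C[Si](C)(C)C | intermediate (not isolated)
17 | (2S,3S)-2-methyl-3-[(3E)-3-methyloct-3-en-7-ynyl]-2-(4-methylpent-3-enyl)oxirane | CC(C)=CCC[C@]1(C)O[C@H]1CC/C(C)=C/CCC#C | intermediate
18 | (6S,7R,10E)-7-bromo-2,6,10-trimethylpentadeca-2,10-dien-14-yn-6-ol | CC(C)=CCC[C@](C)(O)[C@H](Br)CC/C(C)=C/CCC#C | intermediate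
19 | triethylsilyl ether of 18 | CC(C)=CCC[C@](C)(O[Si](CC)(CC)CC)[C@H](Br)CC/C(C)=C/CCC#C | intermediate
20 | alkenylcopper from 19 (Cu on C9, CH2SiMe3 on C8, cis to each other) | CC(C)=CCC[C@](C)(O[Si](CC)(CC)CC)[C@H](Br)CC/C(C)=C/CC/C(C[Si](C)(C)C)=C/[Cu] | intermediate (not isolated)
21 | methyl 3-bromo-5-[(2Z,6E,10R,11S)-10-bromo-7,11,15-trimethyl-11-(triethylsilyloxy)-3-[(trimethylsilyl)methyl]hexadeca-2,6,14-trienyl]-4-(pivaloyloxy)benzoate | CC(C)=CCC[C@](C)(O[Si](CC)(CC)CC)[C@H](Br)CC/C(C)=C/CC/C(C[Si](C)(C)C)=C/Cc1cc(C(=O)OC)cc(Br)c1OC(=O)C(C)(C)C | intermediate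
22 | callophycoic acid H methyl ester O-pivalate | C=C1CC[C@@H]2[C@@](C)(CCC=C(C)C)[C@H](Br)CC[C@@]2(C)[C@@H]1Cc1cc(C(=O)OC)cc(Br)c1OC(=O)C(C)(C)C | intermediate
23 | callophycoic acid H | C=C1CC[C@@H]2[C@@](C)(CCC=C(C)C)[C@H](Br)CC[C@@]2(C)[C@@H]1Cc1cc(C(=O)O)cc(Br)c1O | target

## Step count and risks

Total step count: 16. Longest linear sequence: 13 steps (steps 4–16, from geraniol).

Steps most likely to fail:

Step 15. The hindered β-bromo silyl ether may ionise sluggishly, and a tertiary cation that opens before ring closure can rotate (loss of the C4 configuration) or lose a proton; part of the material may also fold through a boat. The fallback changes how the bromonium ion is generated. It sets out from 21: HF·pyridine in THF removes the triethylsilyl group to give the free bromohydrin F1. Trifluoroacetic anhydride and pyridine convert it into the tertiary trifluoroacetate F2, a far better nucleofuge. Catalytic Me3SiOTf in CH2Cl2 at −78 °C, or simple solvolysis in hexafluoroisopropanol buffered with 2,6-di-tert-butyl-4-methylpyridine, then releases the same bromonium ion by carboxylate departure, and the cascade returns to the route at 22.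

Step 14. Transfer of the α-silylalkyl group from copper to the alkyne may be slow, and the alkenylcopper may be alkylated sluggishly, so that protonated alkene is collected instead of 21. The fallback replaces the stoichiometric carbometalation by a catalytic borylative one and a palladium coupling. It sets out from 19: copper-catalysed syn-borylcupration with C-alkylation (B2pin2, CuCl, Xantphos, NaOtBu, ICH2SiMe3, THF) puts boron on the terminal carbon C9 and the silylmethyl group on C8, giving the alkenyl pinacol boronate F3. Suzuki–Miyaura coupling of F3 with 4 (Pd(PPh3)4, K3PO4, THF/H2O, rt) then forms C9–C11 and returns at 21; the benzylic C–Br should add to zerovalent palladium before the flanked aryl C–Br.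

Step 12. Regiocontrol may be lost through bromide attack at the tertiary carbon C4, or the trisubstituted epoxide may rearrange under Lewis acid. The fallback accepts the other regiochemistry, because both anti bromohydrins collapse to the same bromonium ion. It sets out from 17: MgBr2·OEt2 in Et2O at −20 °C opens the epoxide at C4 with inversion to the tertiary bromide–secondary alcohol F4, and Et3SiOTf/2,6-lutidine gives its triethylsilyl ether F5. The protocol of step 14 with 4 leads through the alkenylcopper F6 to the polyene F7, and HF·pyridine frees the secondary alcohol F8. Tf2O with 2,6-di-tert-butyl-4-methylpyridine in CH2Cl2 at −78 °C forms a secondary triflate that the neighbouring C4 bromine displaces from the rear. This gives the bromonium ion of step 15 and the same allylsilane-terminated cascade, which returns to the route at 22.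

## Further compounds

F1 | step 15 | free bromohydrin from 21 (C4–OH, C3–Br) | CC(C)=CCC[C@](C)(O)[C@H](Br)CC/C(C)=C/CC/C(C[Si](C)(C)C)=C/Cc1cc(C(=O)OC)cc(Br)c1OC(=O)C(C)(C)C
F2 | step 15 | tertiary trifluoroacetate of F1 | CC(C)=CCC[C@](C)(OC(=O)C(F)(F)F)[C@H](Br)CC/C(C)=C/CC/C(C[Si](C)(C)C)=C/Cc1cc(C(=O)OC)cc(Br)c1OC(=O)C(C)(C)C
F3 | step 14 | alkenyl pinacol boronate from 19 (Bpin on C9, CH2SiMe3 on C8, cis) | CC(C)=CCC[C@](C)(O[Si](CC)(CC)CC)[C@H](Br)CC/C(C)=C/CC/C(C[Si](C)(C)C)=C/B1OC(C)(C)C(C)(C)O1
F4 | step 12 | regioisomeric anti bromohydrin from 17 (tertiary C4–Br, secondary C3–OH) | CC(C)=CCC[C@@](C)(Br)[C@@H](O)CC/C(C)=C/CCC#C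
F5 | step 12 | triethylsilyl ether of F4 | CC(C)=CCC[C@@](C)(Br)[C@@H](O[Si](CC)(CC)CC)CC/C(C)=C/CCC#C
F6 | step 12 | alkenylcopper from F5 | CC(C)=CCC[C@@](C)(Br)[C@@H](O[Si](CC)(CC)CC)CC/C(C)=C/CC/C(C[Si](C)(C)C)=C/[Cu]
F7 | step 12 | allylsilane polyene from F6 and 4 | CC(C)=CCC[C@@](C)(Br)[C@@H](O[Si](CC)(CC)CC)CC/C(C)=C/CC/C(C[Si](C)(C)C)=C/Cc1cc(C(=O)OC)cc(Br)c1OC(=O)C(C)(C)C
F8 | step 12 | secondary alcohol from F7 | CC(C)=CCC[C@@](C)(Br)[C@@H](O)CC/C(C)=C/CC/C(C[Si](C)(C)C)=C/Cc1cc(C(=O)OC)cc(Br)c1OC(=O)C(C)(C)C
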